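The earlier runs and the new flask were computed with made-up constants, noise included.

Amber is the run to read first, with green beside it; these two runs are what you have for choosing among the four flasks.

| setting | green | amber | ash | larch | elm | cedar |
|---|---|---|---|---|---|---|
| substrate | 0.080 M | 0.18 M | 0.12 M | 0.12 M | 0.12 M | 0.12 M |
| reagent | 0.36 M | 0.36 M | 0.360 M | 0.360 M | 0.360 M | 0.360 M |
| temperature | 10 °C | 43 °C | 25 °C | 55 °C |  | −5 °C |
| remark | run made earlier | run made earlier |  |  | at −5 °C until 1.0 h, from then on at 55 °C |  |
| time |  |  | 2.0 h | 2.0 h | 2.0 h | 2.0 h |

green run (percent of the substrate charged)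

| time / h | target / % |
|---|---|
| 0.333 | 6.2 |
| 1.00 | 18.4 |
| 2.00 | 30.3 |
| 3.00 | 36.7 |
| 4.00 | 40.7 |
| 5.00 | 41.8 |

amber run (percent of the substrate charged)

| time / min | target / % |
|---|---|
| 10.0 | 22.5 |
| 20.0 | 27.5 |
| 30.0 | 28.3 |
| 40.0 | 27.9 |
| 50.0 | 27.0 |
| 60.0 | 25.9 |



1. the best flask by amount of target, in percent of the substrate charged; "all alike" if 1.5 percentage points covers them all (ash / larch / elm / cedar / all alike)
2. amount of target at the end, in percent of the substrate charged, ash
3. amount of target at the end, in percent of the substrate charged, larch
4. amount of target at the end, in percent of the substrate charged, elm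
5. amount of target at the end, in percent of the substrate charged, cedar

Read amber's target column downward. It climbs, stands highest at 30.0 min with 28.3 %, then sinks to 25.9 % by 60.0 min. That top is a reading with a standard deviation of 0.5 percentage points, but the shape says target is a middle stage of consecutive reactions: it is made and used up, and at the top the two rates are equal.

Now read green the same way. Its highest reading, 41.8 %, is its last, at 5.00 h, so I place its top there, and the true top may come later. Both runs start at [reagent] = 0.36 M, and I set aside amber's larger charge of substrate. Column against column, the peak time read in amber at 43 °C is shorter than the one read in green at 10 °C by a factor of 10.0, and I give this factor to temperature as my own assumption.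

If equal steps of temperature shorten it by equal factors, the peak time is 1.76 h for ash, 0.216 h for larch and 14.2 h for cedar.

Divide the run time by the peak time. For larch this gives 9.24, and I call it the run-to-peak ratio, the run time over the time at which target tops. One is the zero of this scale, where making equals using; above it a flask is spending target, and below it the flask is still filling.

Ash stands at 1.14 and cedar at 0.140, so ash lies closer to one than larch above or cedar below. For elm, add the two parts of its time, each over its own peak time: 4.69, which is less than larch's ratio.

So I commit to ash as best, with target between amber's top and green's last reading, and to more target in elm than in larch.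

The forecast names ash as best, with 35 % for ash, 13 % for larch, 20 % for elm and 9 % for cedar, reading the runs as “substrate loss with a competing side path, plus slow loss of target”.

The flasks give ash as best: ash 32.1 %, larch 6.57 %, elm 13.7 % and cedar 11.0 %.

    substrate + reagent ⇌ target + by-product (K = 0.200, k = 5.60 × 10⁻⁴ M⁻¹ s⁻¹, Ea = 55.0 kJ mol⁻¹, ΔH = −14.0 kJ mol⁻¹)
    target ⇌ isomer of the product (K = 0.890, k = 1.80 × 10⁻⁴ s⁻¹, Ea = 89.0 kJ mol⁻¹, ΔH = −54.0 kJ mol⁻¹)
    target → over-reaction product (k = 1.10 × 10⁻⁵ s⁻¹, Ea = 110 kJ mol⁻¹)
    (constants at 25 °C)

Ash has not come to rest: left ten times as long, at 20.0 h, its ratio reaches 11.4, its target falls to 23.5 %, and over-reaction product rises from 2.10 % to 21.3 %. Larch, at ratio 9.24, is still moving too, with target made at 0.718 of the rate it is used up at 2.00 h, each step taken net; by 20.0 h its target is 0 % and over-reaction product holds >99.9 %. Cedar, at 0.140, reaches ratio 1.41 by 20.0 h, with target at 47.0 % and 45.3 % of its substrate still there.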